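**Retrosynthetic overview**
1. Moracin Q ⇒ its tri-O-benzyl ether, cleaved by one global hydrogenolysis at the end. The C5–OMe group is carried from the first compound.
2. The furan ring (closed last, O1–C2) and the benzene ring (re-aromatised by loss of MeOH) ⇒ a 5,6-disubstituted 3-(benzyloxy)-4,4-dimethoxycyclohex-2-enone holding two 1,4-dicarbonyl pairs.
3. Key disconnection, both dissonant bonds in one flask. C4–CH2 = kinetic enolate of 3-methylbutan-2-one + a p-quinone monoketal, which is electrophilic at the carbon alpha to its masked C5 carbonyl (an enolonium equivalent). C3a–C3 = the ring enolate so formed + an α-bromo ketone (second enolonium equivalent).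
4. Quinone monoketal ⇒ 3-(benzyloxy)-4-methoxyphenol ⇒ O-benzylisovanillin. Bromo ketone ⇒ 3',5'-bis(benzyloxy)acetophenone.
5. Ring order: both benzene rings are bought. The trioxygenated one is dearomatised, alkylated twice and re-aromatised, and the furan ring forms last.

Assumption: the target SMILES holds no stereocentre (moracin Q is achiral), so there is no enantiomer to control. The stereocentres of transient intermediates are racemic and are erased on aromatisation.

Step 1
Reactants: 1 3-(benzyloxy)-4-methoxybenzaldehyde (O-benzylisovanillin)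
Product: 3 3-(benzyloxy)-4-methoxyphenol, via aryl formate 2 (not isolated)
Conditions: 30% aq. H2O2 (1.3 equiv), H2SO4 (cat.), MeOH, rt
Reagents that add atoms: hydrogen peroxide, OO
Why: In this acid-catalysed Dakin-type (Baeyer–Villiger) oxidation the aryl group para to OMe migrates to oxygen in the peroxyhemiacetal and formate 2 is methanolysed in situ, while the benzyl ether is inert and no stereocentre is formed.

Step 2
Reactants: 3 3-(benzyloxy)-4-methoxyphenol
Product: 4 3-(benzyloxy)-4,4-dimethoxycyclohexa-2,5-dien-1-one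
Conditions: PhI(OAc)2 (1.05 equiv), MeOH, 0 °C; NaHCO3 work-up
Reagents that add atoms: methanol, CO
Why: In this oxidative dearomatisation of a 4-methoxyphenol with a trivalent iodine reagent, methanol traps the phenoxenium ion at the para carbon that already carries OMe, giving the p-quinone monoketal with no stereocentre.

Step 3
Reactants: 5 1-[3,5-bis(benzyloxy)phenyl]ethan-1-one
Product: 6 1-[3,5-bis(benzyloxy)phenyl]-2-bromoethan-1-one
Conditions: CuBr2 (2.1 equiv), EtOAc–CHCl3 (1:1), reflux
Reagents that add atoms: CuBr2 (copper dibromide), [Cu+2].[Br-].[Br-]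
Why: King–Ostrum α-bromination goes through the copper-bound enol, so the activated resorcinol ring and the benzyl ethers are spared and the natively nucleophilic α-carbon becomes electrophilic, with no stereocentre formed.

Step 4
Reactants: 4 3-(benzyloxy)-4,4-dimethoxycyclohexa-2,5-dien-1-one; 6 1-[3,5-bis(benzyloxy)phenyl]-2-bromoethan-1-one; 7 3-methylbutan-2-one
Product: 12 1-{6-(benzyloxy)-2-[3,5-bis(benzyloxy)phenyl]-5-methoxy-1-benzofuran-4-yl}-3-methylbutan-2-one (tri-O-benzylmoracin Q), via lithium enolate 8 (not isolated), via ring enolate 9 (not isolated), via diketone ketal 10 (not isolated), via diketo phenol 11 (not isolated)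
Conditions: 7 (1.05 equiv), LiN(i-Pr)2 (1.05 equiv), THF, −78 °C; 4 added slowly, −78 to −20 °C; DMPU, 6 (1.2 equiv), −78 to 0 °C; then anhydrous 4 M HCl in dioxane (acid promoter), 0 to 40 °C
Reagents that add atoms: none
Why: Proposed new method: this is a one-flask Michael addition–enolate alkylation–aromatising cyclodehydration in which kinetic enolate 8 attacks the unsubstituted enone carbon of 4 that lies alpha to the masked C5 carbonyl (4 acts as an enolonium equivalent, the competing 1,2-aldolate at the vinylogous-ester carbonyl is reversible and drains to the 1,4-adduct on warming, and the benzyloxy-bearing double bond is deactivated), the regiodefined cross-conjugated enolate 9 (Stork–Danheiser type) is C-alkylated by the second enolonium equivalent 6 in a fast SN2 step, and anhydrous acid then ionises the ketal, expels MeOH to re-aromatise (10 to 11) and dehydrates the 2-hydroxybenzyl aryl ketone to the furan (Paal–Knorr type), erasing the two transient racemic stereocentres; the closest known reaction types are conjugate additions of stabilised carbanions and organometallics to p-quinone monoketals followed by acid aromatisation to 3-substituted 4-methoxyphenols, three-component conjugate addition–enolate trapping, and 1,4-diketone synthesis from enolates and α-halo ketones.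

Step 5
Reactants: 12 tri-O-benzylmoracin Q
Product: 13 1-[2-(3,5-dihydroxyphenyl)-6-hydroxy-5-methoxy-1-benzofuran-4-yl]-3-methylbutan-2-one (moracin Q)
Conditions: H2 (1 atm), Pd on carbon (10 wt % Pd), EtOAc–MeOH, rt, stopped after uptake of 3 equiv H2
Reagents that add atoms: none
Why: Catalytic hydrogenolysis cleaves the three aryl benzyl ethers, while the aryl methyl ether, the non-conjugated ketone and the aromatic 2-arylbenzofuran are inert at 1 atm and rt, and no stereocentre is present or formed.

**Compound list**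
1 | 3-(benzyloxy)-4-methoxybenzaldehyde | COc1ccc(C=O)cc1OCc1ccccc1 | starting material
2 | 3-(benzyloxy)-4-methoxyphenyl formate | COc1ccc(OC=O)cc1OCc1ccccc1 | intermediate
3 | 3-(benzyloxy)-4-methoxyphenol | COc1ccc(O)cc1OCc1ccccc1 | intermediate
4 | 3-(benzyloxy)-4,4-dimethoxycyclohexa-2,5-dien-1-one | COC1(OC)C=CC(=O)C=C1OCc1ccccc1 | intermediate
5 | 1-[3,5-bis(benzyloxy)phenyl]ethan-1-one | CC(=O)c1cc(OCc2ccccc2)cc(OCc2ccccc2)c1 | starting material
6 | 1-[3,5-bis(benzyloxy)phenyl]-2-bromoethan-1-one | O=C(CBr)c1cc(OCc2ccccc2)cc(OCc2ccccc2)c1 | intermediate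
7 | 3-methylbutan-2-one | CC(=O)C(C)C | starting material
8 | lithium 3-methylbut-1-en-2-olate | [Li+].[O-]C(=C)C(C)C | intermediate
9 | lithium 5-(benzyloxy)-4,4-dimethoxy-3-(3-methyl-2-oxobutyl)cyclohexa-1,5-dien-1-olate (racemic) | [Li+].[O-]C1=CC(CC(=O)C(C)C)C(OC)(OC)C(OCc2ccccc2)=C1 | intermediate
10 | 3-(benzyloxy)-6-{2-[3,5-bis(benzyloxy)phenyl]-2-oxoethyl}-4,4-dimethoxy-5-(3-methyl-2-oxobutyl)cyclohex-2-en-1-one (racemic, trans expected, both centres vanish later) | COC1(OC)C(OCc2ccccc2)=CC(=O)C(CC(=O)c2cc(OCc3ccccc3)cc(OCc3ccccc3)c2)C1CC(=O)C(C)C | intermediate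
11 | 1-[3-(benzyloxy)-6-{2-[3,5-bis(benzyloxy)phenyl]-2-oxoethyl}-5-hydroxy-2-methoxyphenyl]-3-methylbutan-2-one | COc1c(OCc2ccccc2)cc(O)c(CC(=O)c2cc(OCc3ccccc3)cc(OCc3ccccc3)c2)c1CC(=O)C(C)C | intermediate
12 | 1-{6-(benzyloxy)-2-[3,5-bis(benzyloxy)phenyl]-5-methoxy-1-benzofuran-4-yl}-3-methylbutan-2-one | COc1c(OCc2ccccc2)cc2oc(-c3cc(OCc4ccccc4)cc(OCc4ccccc4)c3)cc2c1CC(=O)C(C)C | intermediate
13 | moracin Q, 1-[2-(3,5-dihydroxyphenyl)-6-hydroxy-5-methoxy-1-benzofuran-4-yl]-3-methylbutan-2-one (achiral) | COc1c(O)cc2oc(-c3cc(O)cc(O)c3)cc2c1CC(=O)C(C)C | target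

**Total step count:** 5. **Longest linear sequence:** 4 (steps 1, 2, 4, 5).

**Steps most likely to fail**

**Step 4 (highest risk).** There are four ways it can go wrong:
- The lithium enolate may stay at the 1,2-adduct.
- Enolate 9 may deprotonate 6 or attack its carbonyl instead of displacing bromide.
- In the acid stage, the isopropyl ketone may close a furan onto the ketal carbon.
- In the acid stage, the two ketones may condense to an indene.

The fallback sets out from 4 and comes back at 12, and it separates the two bond formations.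
- Enolate 8 is added to 4 as before, but enolate 9 is quenched with aqueous NH4Cl. This gives racemic 3-(benzyloxy)-4,4-dimethoxy-5-(3-methyl-2-oxobutyl)cyclohex-2-en-1-one F1.
- Catalytic camphorsulfonic acid in dry CH2Cl2 aromatises F1, with loss of MeOH, to 1-[3-(benzyloxy)-5-hydroxy-2-methoxyphenyl]-3-methylbutan-2-one F2.
- N-Iodosuccinimide in MeCN at 0 °C iodinates F2 ortho to the OH and para to the benzyloxy group. This gives 1-[3-(benzyloxy)-5-hydroxy-6-iodo-2-methoxyphenyl]-3-methylbutan-2-one F3.
- Commercial 3,5-bis(benzyloxy)benzaldehyde is homologated with dimethyl (1-diazo-2-oxopropyl)phosphonate, K2CO3 and MeOH to 1,3-bis(benzyloxy)-5-ethynylbenzene F4.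
- Sonogashira coupling of F3 and F4 (PdCl2(PPh3)2, CuI, Et3N, DMF, 60 °C) gives 1-[3-(benzyloxy)-6-{[3,5-bis(benzyloxy)phenyl]ethynyl}-5-hydroxy-2-methoxyphenyl]-3-methylbutan-2-one F5. This closes in the same flask by 5-endo-dig attack of the phenol to give 12.

**Step 5.** The C2=C3 bond of the furan may be partly saturated, or the hindered C6 benzyl ether may lag. The fallback sets out from 12 and comes back at 13. It replaces reduction by a Lewis-acid cleavage: BCl3 with pentamethylbenzene as benzyl-cation trap, CH2Cl2, −78 °C, MeOH quench. The aryl methyl ether survives at this temperature. No new compound F0 is made on the way.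

**Step 2.** Monoketal 4 is acid-sensitive, and over-oxidation or loss of a methoxy group would give a quinone. The fallback sets out from 3 and comes back at 4.
- O-Methylation of 3 (MeI, K2CO3, acetone) gives 2-(benzyloxy)-1,4-dimethoxybenzene F6.
- Anodic oxidation (Pt anode, KOH, MeOH, 0 °C, undivided cell) gives the quinone bisketal 1-(benzyloxy)-3,3,6,6-tetramethoxycyclohexa-1,4-diene F7.
- Brief treatment with aqueous AcOH in acetone at 0 °C hydrolyses only one ketal, the one whose allyl cation is stabilised by the benzyloxy group. That is the ketal not adjacent to the benzyloxy-bearing carbon, so the product is 4.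

**Further compounds**
F1 | step 4 | 3-(benzyloxy)-4,4-dimethoxy-5-(3-methyl-2-oxobutyl)cyclohex-2-en-1-one (racemic) | COC1(OC)C(OCc2ccccc2)=CC(=O)CC1CC(=O)C(C)C
F2 | step 4 | 1-[3-(benzyloxy)-5-hydroxy-2-methoxyphenyl]-3-methylbutan-2-one | COc1c(OCc2ccccc2)cc(O)cc1CC(=O)C(C)C
F3 | step 4 | 1-[3-(benzyloxy)-5-hydroxy-6-iodo-2-methoxyphenyl]-3-methylbutan-2-one | COc1c(OCc2ccccc2)cc(O)c(I)c1CC(=O)C(C)C
F4 | step 4 | 1,3-bis(benzyloxy)-5-ethynylbenzene | C#Cc1cc(OCc2ccccc2)cc(OCc2ccccc2)c1
F5 | step 4 | 1-[3-(benzyloxy)-6-{[3,5-bis(benzyloxy)phenyl]ethynyl}-5-hydroxy-2-methoxyphenyl]-3-methylbutan-2-one | COc1c(OCc2ccccc2)cc(O)c(C#Cc2cc(OCc3ccccc3)cc(OCc3ccccc3)c2)c1CC(=O)C(C)C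
F0 | step 5 | none | none
F6 | step 2 | 2-(benzyloxy)-1,4-dimethoxybenzene | COc1ccc(OC)c(OCc2ccccc2)c1
F7 | step 2 | 1-(benzyloxy)-3,3,6,6-tetramethoxycyclohexa-1,4-diene | COC1(OC)C=CC(OC)(OC)C(OCc2ccccc2)=C1
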